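A direct plan would start from ring B: a MOM-protected benzyl chloride A1 (three steps from the hydroxy aldehyde) would be turned into its zinc reagent and acylated with trifluorobenzoyl chloride A2 to give deoxybenzoin A3.
Formylation and displacement of an ortho fluoride would close the pyranone (difluoroisoflavone A4); a tertiary allylic alkoxide would replace both remaining fluorides (bis-ether A5), and a double Claisen rearrangement would give the 6,8-diprenyl compound A6 before the acetal is removed.
Weakest would be the twofold fluoride displacement on the finished isoflavone: a bulky, basic alkoxide must attack twice, the second time next to the carbonyl, while C2 of the pyranone is open to the same alkoxide, all on late material.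
Next would be the double Claisen rearrangement: nothing decides which ether moves first, the 7-ether can reach C6 as well as C8, and an ether left without a free ortho carbon would end as a 1,1-dimethylallyl group or lose isoprene, so the place of both prenyl groups would be left to chance one step from the end.
Third would be the run-up: protection, reduction and chlorination would only turn an aldehyde into a benzyl chloride, and three fluorine atoms would be carried as stand-ins for oxygen, many steps for no gain in skeleton.
The target has no stereocentre, and the fluoride-displacing ring closure itself would be sound; what the plan would not control is where the sigmatropic shifts end.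

**Plan of the new route**

The retrosynthesis cuts C3–C1' (ring B from ring C) together with O1–C2, then C2–C3 (C2 comes from an amide acetal), and last the two ring A–prenyl bonds at C6 and C8, which are therefore the first bonds made.
Ring A is bought and finished first: in 3,5-diprenylated 2,4,6-trihydroxyacetophenone the acetyl carbon (future C4) lies on a mirror plane between two equivalent hydroxyls, so whichever of them becomes O1 gives the same 5-oxy-6,8-diprenyl pattern.
Ring B is joined next and the pyranone (ring C) closes last, from the C2 side and in the same operation: the enaminone α-carbon (future C3) is the only nucleophilic C–H carbon, ring A (C4a to C8a) bearing no hydrogen, and C1' of ring B, para to O4' and ortho to the 2'-methoxy group, is innately nucleophilic too, so these two carbons of like polarity are joined after ring B has been turned into an aryl-λ3-iodane (polarity reversal).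
No fluoride is displaced, no allyl ether rearranges and no prenyl group is introduced after the first step; ring B enters as a commercial boronic acid, so the benzyl chloride run-up is gone.

Key step: step 6

Remark: the target has no stereocentre and its prenyl double bonds carry no E/Z label; the only geometric descriptor in the route is that of the E-enaminone 6.

**Route**

Step 1
Reactants: 1 1-(2,4,6-trihydroxyphenyl)ethan-1-one (2,4,6-trihydroxyacetophenone); 2 1-bromo-3-methylbut-2-ene (prenyl bromide)
Product: 3 1-[2,4,6-trihydroxy-3,5-bis(3-methylbut-2-enyl)phenyl]ethan-1-one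
Conditions: 2 (2.1 equiv), 10 % aq KOH (2.2 equiv), 0 °C → rt; NaH2PO4 work-up
Reagents that add atoms: none
Why: Twofold C-alkylation of the ambident phloroglucinol phenoxide by the allylic bromide (the laboratory counterpart of aromatic prenyl transfer in the biosynthesis of prenylated acylphloroglucinols) should work because in water the oxygens are solvated and the soft ring carbons react, C3 and C5 are the only free carbons and are equivalent, and two equivalents of 2 at 0 °C should hold back the gem-diprenylated dienones.

Step 2
Reactants: 3 1-[2,4,6-trihydroxy-3,5-bis(3-methylbut-2-enyl)phenyl]ethan-1-one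
Product: 4 1-[2-hydroxy-4,6-bis(methoxymethoxy)-3,5-bis(3-methylbut-2-enyl)phenyl]ethan-1-one
Conditions: MOMCl (2.2 equiv), iPr2NEt (3 equiv), CH2Cl2, 0 °C → rt
Reagents that add atoms: chloromethyl methyl ether, COCCl
Why: O-alkylation by the hard α-chloro ether (MOM protection) takes the para hydroxyl and one of the two equivalent ortho hydroxyls, while the remaining ortho hydroxyl, tied to the acetyl oxygen by a hydrogen bond, stays free under amine base, and the acetals are needed because free acidic phenols would be methylated by the amide acetal and arylated in the key step.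

Step 3
Reactants: 4 1-[2-hydroxy-4,6-bis(methoxymethoxy)-3,5-bis(3-methylbut-2-enyl)phenyl]ethan-1-one; 5 1,1-dimethoxy-N,N-dimethylmethanamine (N,N-dimethylformamide dimethyl acetal)
Product: 6 (E)-3-(dimethylamino)-1-[2-hydroxy-4,6-bis(methoxymethoxy)-3,5-bis(3-methylbut-2-enyl)phenyl]prop-2-en-1-one
Conditions: 5 (3 equiv), toluene, 90 °C, MeOH distilled off
Reagents that add atoms: none
Why: Condensation of the methyl ketone with the amide acetal (enaminone formation) adds the carbon that becomes C2 under neutral conditions that leave acetals and prenyl groups alone, and the E geometry follows from the conjugated, chelated vinylogous amide.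

Step 4
Reactants: 7 (4-hydroxy-2-methoxyphenyl)boronic acid
Product: 8 [4-(acetyloxy)-2-methoxyphenyl]boronic acid
Conditions: Ac2O (1.2 equiv), pyridine (1.5 equiv), CH2Cl2, 0 °C → rt; aqueous work-up at pH 5
Reagents that add atoms: acetic anhydride, CC(=O)OC(C)=O
Why: O-acetylation (acyl transfer with pyridine as base and nucleophilic catalyst) masks the phenol that trivalent iodine would otherwise oxidise, the aryl acetate survives the acidic iodonium formation yet leaves by mild methanolysis at the end, and any mixed boron acetate is hydrolysed back to the boronic acid on work-up.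

Step 5
Reactants: 8 [4-(acetyloxy)-2-methoxyphenyl]boronic acid; 9 2-[bis(acetyloxy)-λ3-iodanyl]-1,3,5-trimethylbenzene (iodomesitylene diacetate)
Product: 11 [4-(acetyloxy)-2-methoxyphenyl](2,4,6-trimethylphenyl)iodonium trifluoromethanesulfonate, via iodomesitylene bis(triflate) 10 (not isolated)
Conditions: 9 (1.0 equiv), TfOH (2.0 equiv), CH2Cl2, −30 °C; then 8 (1.05 equiv), −30 → 0 °C; precipitation with Et2O
Reagents that add atoms: trifluoromethanesulfonic acid, OS(=O)(=O)C(F)(F)F
Why: Boron-to-iodine aryl transfer (ipso substitution of an arylboronic acid by an acid-activated λ3-iodane, the regiospecific synthesis of unsymmetrical diaryliodonium triflates) puts iodine exactly at C1' of ring B because the C–B bond fixes the site, and the low temperature should keep protodeboronation of the donor-rich boronic acid behind the transfer.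

Step 6
Reactants: 6 (E)-3-(dimethylamino)-1-[2-hydroxy-4,6-bis(methoxymethoxy)-3,5-bis(3-methylbut-2-enyl)phenyl]prop-2-en-1-one; 11 [4-(acetyloxy)-2-methoxyphenyl](2,4,6-trimethylphenyl)iodonium trifluoromethanesulfonate
Product: 13 4-[5,7-bis(methoxymethoxy)-6,8-bis(3-methylbut-2-enyl)-4-oxochromen-3-yl]-3-methoxyphenyl acetate, via 2-(dimethylamino)isoflavanone 12 (not isolated)
Conditions: 11 (1.3 equiv), [Cu(MeCN)4]PF6 (10 mol %), 2,6-di-tert-butylpyridine (1.2 equiv), CH2Cl2, 0 → 30 °C, Ar
Reagents that add atoms: none
Why: Proposed new method: monovalent copper should add oxidatively to iodonium salt 11 on the side of its less hindered aryl group (the mesityl group, blocked at both ortho positions, stays on iodine as iodomesitylene), the aryl species of trivalent copper so formed should be attacked by the α-carbon of the push–pull enaminone 6, and reductive elimination should make the C3–C1' bond and leave an α-aryl iminium ion, to whose carbon the hydrogen-bonded ortho hydroxyl adds (aminal 12) before dimethylamine leaves, taking the triflic acid with it as its salt, and the pyranone becomes aromatic. The closest known reaction types are the copper-catalysed C-arylation of enamines, enamides, silyl enol ethers and indoles by diaryliodonium salts and the electrophile-triggered closure of 2-hydroxyaryl enaminones to 3-substituted chromones (with iodine or sulfenyl electrophiles); the α-aryl enaminone that lies between the two events is the species that closes of its own accord in the deoxybenzoin–amide acetal synthesis of isoflavones. The pyranone is the only ring closed, by O1–C2 bond formation in a 6-exo-trig mode at the C=N+ bond (6-endo-trig at the C2=C3 bond if the iminium ion first loses its α-proton), both favoured and both prepared by the hydrogen-bonded six-membered array already present in 6. The two stereocentres of 12 (C2 and C3) are lost again on elimination, so no stereocontrol is needed. The selectivity needed is C-arylation of the enaminone in preference to arylation of the two prenyl double bonds or of the phenol oxygen, and it should be secured by the much higher π-nucleophilicity of the vinylogous amide carbon compared with a trisubstituted alkene, by the absence of any C–H bond on ring A, and by the hindered pyridine, which keeps the medium free both of phenoxide and of the acid that would close 6 to the C3-unsubstituted chromone. Because the two ortho oxygens of ring A were equivalent before protection, only the 6,8-diprenyl chromone can form.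

Step 7
Reactants: 13 4-[5,7-bis(methoxymethoxy)-6,8-bis(3-methylbut-2-enyl)-4-oxochromen-3-yl]-3-methoxyphenyl acetate
Product: 15 5,7-dihydroxy-3-(4-hydroxy-2-methoxyphenyl)-6,8-bis(3-methylbut-2-enyl)chromen-4-one (the target), via bis-MOM phenol 14 (not isolated)
Conditions: K2CO3 (1.5 equiv), MeOH, rt; then 3 M aq HCl to pH 1, 40 °C, stopped at full conversion
Reagents that add atoms: none
Why: Methoxide-mediated transesterification frees the 4'-phenol and acid-catalysed methanolysis of the two aryl MOM acetals then frees O5 and O7, and dilute acid at 40 °C for a short time should leave the prenyl double bonds, the aryl methyl ether and the pyranone untouched.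

**Compound list**

1 | 1-(2,4,6-trihydroxyphenyl)ethan-1-one | CC(=O)c1c(O)cc(O)cc1O | starting material
2 | 1-bromo-3-methylbut-2-ene | CC(C)=CCBr | starting material
3 | 1-[2,4,6-trihydroxy-3,5-bis(3-methylbut-2-enyl)phenyl]ethan-1-one | CC(=O)c1c(O)c(CC=C(C)C)c(O)c(CC=C(C)C)c1O | intermediate
4 | 1-[2-hydroxy-4,6-bis(methoxymethoxy)-3,5-bis(3-methylbut-2-enyl)phenyl]ethan-1-one | CC(=O)c1c(O)c(CC=C(C)C)c(OCOC)c(CC=C(C)C)c1OCOC | intermediate
5 | 1,1-dimethoxy-N,N-dimethylmethanamine | COC(OC)N(C)C | starting material
6 | (E)-3-(dimethylamino)-1-[2-hydroxy-4,6-bis(methoxymethoxy)-3,5-bis(3-methylbut-2-enyl)phenyl]prop-2-en-1-one | CN(C)/C=C/C(=O)c1c(O)c(CC=C(C)C)c(OCOC)c(CC=C(C)C)c1OCOC | intermediate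
7 | (4-hydroxy-2-methoxyphenyl)boronic acid | COc1cc(O)ccc1B(O)O | starting material
8 | [4-(acetyloxy)-2-methoxyphenyl]boronic acid | COc1cc(OC(C)=O)ccc1B(O)O | intermediate
9 | 2-[bis(acetyloxy)-λ3-iodanyl]-1,3,5-trimethylbenzene | CC(=O)OI(OC(C)=O)c1c(C)cc(C)cc1C | starting material
10 | 2-[bis(trifluoromethanesulfonyloxy)-λ3-iodanyl]-1,3,5-trimethylbenzene (not isolated) | Cc1cc(C)c(I(OS(=O)(=O)C(F)(F)F)OS(=O)(=O)C(F)(F)F)c(C)c1 | intermediate
11 | [4-(acetyloxy)-2-methoxyphenyl](2,4,6-trimethylphenyl)iodonium trifluoromethanesulfonate | COc1cc(OC(C)=O)ccc1[I+]c1c(C)cc(C)cc1C.[O-]S(=O)(=O)C(F)(F)F | intermediate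
12 | 4-[2-(dimethylamino)-5,7-bis(methoxymethoxy)-6,8-bis(3-methylbut-2-enyl)-4-oxochroman-3-yl]-3-methoxyphenyl acetate (mixture of diastereomers, not isolated) | CN(C)C1Oc2c(CC=C(C)C)c(OCOC)c(CC=C(C)C)c(OCOC)c2C(=O)C1c1ccc(OC(C)=O)cc1OC | intermediate
13 | 4-[5,7-bis(methoxymethoxy)-6,8-bis(3-methylbut-2-enyl)-4-oxochromen-3-yl]-3-methoxyphenyl acetate | COc1cc(OC(C)=O)ccc1-c1coc2c(CC=C(C)C)c(OCOC)c(CC=C(C)C)c(OCOC)c2c1=O | intermediate
14 | 3-(4-hydroxy-2-methoxyphenyl)-5,7-bis(methoxymethoxy)-6,8-bis(3-methylbut-2-enyl)chromen-4-one (not isolated) | COc1cc(O)ccc1-c1coc2c(CC=C(C)C)c(OCOC)c(CC=C(C)C)c(OCOC)c2c1=O | intermediate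
15 | 5,7-dihydroxy-3-(4-hydroxy-2-methoxyphenyl)-6,8-bis(3-methylbut-2-enyl)chromen-4-one | COc1cc(O)ccc1-c1coc2c(CC=C(C)C)c(O)c(CC=C(C)C)c(O)c2c1=O | target

**Step count and risks**

Total step count: 7. Longest linear sequence: 5 steps (steps 1, 2, 3, 6 and 7); steps 4 and 5 are the two-step branch that prepares ring B.

Steps most likely to fail:

1. Step 6 (the proposed new method). What may go wrong: arylation of a prenyl double bond or of the phenol oxygen instead of the enaminone carbon, transfer of the mesityl group, or closure of 6 to the C3-unsubstituted chromone before the aryl group arrives. The fallback uses known chemistry and sets out from 6. I2 (1.05 equiv) in CHCl3 at 0 °C would iodinate the α-carbon and close the ring with loss of dimethylamine to give 3-iodo-5,7-bis(methoxymethoxy)-6,8-bis(3-methylbut-2-enyl)chromen-4-one F1; no free phenol is left there to add to an iodonium ion on a prenyl group. Suzuki–Miyaura coupling of F1 with the unprotected boronic acid 7 (Pd(PPh3)4 as source of zerovalent palladium, Na2CO3, DME–H2O, 80 °C) would give phenol 14. The route is rejoined at 14, before the acid stage of step 7; steps 4 and 5 would then not be needed.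

2. Step 1. What may go wrong: O-alkylation, stopping at the mono-prenyl stage, and over-alkylation to gem-diprenyl cyclohexadienones, all of which drain material at the outset. The fallback replaces phenoxide alkylation by directed metalation and sets out from prenyl bromide 2 and bought benzene-1,3,5-triol F2. Exhaustive protection (NaH, MOMCl, DMF) would give 1,3,5-tris(methoxymethoxy)benzene F3. Lithiation between two acetal oxygens (n-BuLi, THF, 0 °C), transmetalation with CuBr·SMe2 and alkylation with 2 would give 1,3,5-tris(methoxymethoxy)-2-(3-methylbut-2-enyl)benzene F4, and a second cycle 1,3,5-tris(methoxymethoxy)-2,4-bis(3-methylbut-2-enyl)benzene F5. A third lithiation at the last ring C–H and acylation with N-methoxy-N-methylacetamide would give 1-[2,4,6-tris(methoxymethoxy)-3,5-bis(3-methylbut-2-enyl)phenyl]ethan-1-one F6. Brief treatment with dilute HCl in MeOH at rt would then remove one acetal ortho to the carbonyl, helped by chelation. The route is rejoined at 4, so step 2 is skipped as well.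

3. Step 7. What may go wrong: acid-induced addition of the freed 5- and 7-hydroxyls to the neighbouring prenyl double bonds (closure to dimethylchromans) during acetal cleavage. The fallback avoids acid altogether by using allyl ethers in place of the acetals and sets out from 3. Allyl bromide with K2CO3 in acetone would give 1-[2-hydroxy-4,6-bis(prop-2-enyloxy)-3,5-bis(3-methylbut-2-enyl)phenyl]ethan-1-one F7. Amide acetal 5 would give (E)-3-(dimethylamino)-1-[2-hydroxy-4,6-bis(prop-2-enyloxy)-3,5-bis(3-methylbut-2-enyl)phenyl]prop-2-en-1-one F8. The conditions of step 6 with 11 would give 4-[6,8-bis(3-methylbut-2-enyl)-4-oxo-5,7-bis(prop-2-enyloxy)chromen-3-yl]-3-methoxyphenyl acetate F9. Pd(PPh3)4 (zerovalent palladium) with K2CO3 in MeOH at rt would then methanolyse the acetate and pass both allyl groups to methanol through π-allylpalladium intermediates. The route is rejoined at the target 15.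

**Further compounds**

F1 | step 6 | 3-iodo-5,7-bis(methoxymethoxy)-6,8-bis(3-methylbut-2-enyl)chromen-4-one | O=c1c(I)coc2c(CC=C(C)C)c(OCOC)c(CC=C(C)C)c(OCOC)c12
F2 | step 1 | benzene-1,3,5-triol (bought) | Oc1cc(O)cc(O)c1
F3 | step 1 | 1,3,5-tris(methoxymethoxy)benzene | COCOc1cc(OCOC)cc(OCOC)c1
F4 | step 1 | 1,3,5-tris(methoxymethoxy)-2-(3-methylbut-2-enyl)benzene | COCOc1cc(OCOC)c(CC=C(C)C)c(OCOC)c1
F5 | step 1 | 1,3,5-tris(methoxymethoxy)-2,4-bis(3-methylbut-2-enyl)benzene | COCOc1cc(OCOC)c(CC=C(C)C)c(OCOC)c1CC=C(C)C
F6 | step 1 | 1-[2,4,6-tris(methoxymethoxy)-3,5-bis(3-methylbut-2-enyl)phenyl]ethan-1-one | CC(=O)c1c(OCOC)c(CC=C(C)C)c(OCOC)c(CC=C(C)C)c1OCOC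
F7 | step 7 | 1-[2-hydroxy-4,6-bis(prop-2-enyloxy)-3,5-bis(3-methylbut-2-enyl)phenyl]ethan-1-one | CC(=O)c1c(O)c(CC=C(C)C)c(OCC=C)c(CC=C(C)C)c1OCC=C
F8 | step 7 | (E)-3-(dimethylamino)-1-[2-hydroxy-4,6-bis(prop-2-enyloxy)-3,5-bis(3-methylbut-2-enyl)phenyl]prop-2-en-1-one | CN(C)/C=C/C(=O)c1c(O)c(CC=C(C)C)c(OCC=C)c(CC=C(C)C)c1OCC=C
F9 | step 7 | 4-[6,8-bis(3-methylbut-2-enyl)-4-oxo-5,7-bis(prop-2-enyloxy)chromen-3-yl]-3-methoxyphenyl acetate | COc1cc(OC(C)=O)ccc1-c1coc2c(CC=C(C)C)c(OCC=C)c(CC=C(C)C)c(OCC=C)c2c1=O
A1 | direct plan | 1-(chloromethyl)-2-methoxy-4-(methoxymethoxy)benzene | COCOc1ccc(CCl)c(OC)c1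
A2 | direct plan | 2,4,6-trifluorobenzoyl chloride | O=C(Cl)c1c(F)cc(F)cc1F
A3 | direct plan | 2-[2-methoxy-4-(methoxymethoxy)phenyl]-1-(2,4,6-trifluorophenyl)ethan-1-one | COCOc1ccc(CC(=O)c2c(F)cc(F)cc2F)c(OC)c1
A4 | direct plan | 5,7-difluoro-3-[2-methoxy-4-(methoxymethoxy)phenyl]chromen-4-one | COCOc1ccc(-c2coc3cc(F)cc(F)c3c2=O)c(OC)c1
A5 | direct plan | 3-[2-methoxy-4-(methoxymethoxy)phenyl]-5,7-bis[(2-methylbut-3-en-2-yl)oxy]chromen-4-one | COCOc1ccc(-c2coc3cc(OC(C)(C)C=C)cc(OC(C)(C)C=C)c3c2=O)c(OC)c1
A6 | direct plan | 5,7-dihydroxy-3-[2-methoxy-4-(methoxymethoxy)phenyl]-6,8-bis(3-methylbut-2-enyl)chromen-4-one | COCOc1ccc(-c2coc3c(CC=C(C)C)c(O)c(CC=C(C)C)c(O)c3c2=O)c(OC)c1
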